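Time is the thing to watch in these flasks. Target, once born, turns into its isomer and back, so its share depends on how long ago it was born. The four flasks take the same charges in different ways.

| flask | starting material | second substrate | reagent | free catalyst | time | remark | temperature |
|---|---|---|---|---|---|---|---|
| south-west | 0.010 M | 1.00 equiv (fed, over 15 s) | 1.00 equiv | 0.5 mol% | 40 s | the addition at −35 °C, then warmed to 5 °C; the feed brings no volume worth counting |  |
| east | 0.010 M (fed, over 15 s) | 1.00 equiv | 1.00 equiv | 0.5 mol% | 40 s | all else is in the flask from the start; the feed brings no volume worth counting | 5 °C |
| south-east | 0.010 M | 1.00 equiv (in portions, 2, over 15 s) | 1.00 equiv | 0.5 mol% | 40 s | first portion at the start, last at 15 s | 5 °C |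
| north-west | 0.010 M | 1.00 equiv | 1.00 equiv | 0.5 mol% | 40 s | everything together at the start | 5 °C |

- the best flask by share of target in target plus isomer of the product; "all alike" if 1.5 percentage points covers them all (south-west / east / south-east / north-west / all alike)
- share of target in target plus isomer of the product at the end, south-west
- share of target in target plus isomer of the product at the end, east
- share of target in target plus isomer of the product at the end, south-east
- share of target in target plus isomer of the product at the end, north-west

- all constants are for 5 °C and move with temperature by the activation energies and enthalpies

    reagent + catalyst intermediate A → free catalyst + target (k1 = 310 /M/s, Ea1 = 42.0 kJ/mol)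
    reagent + catalyst intermediate B → free catalyst + second product (k2 = 1570 /M/s, Ea2 = 41.0 kJ/mol)
    starting material + free catalyst ⇌ catalyst intermediate A (K3 = 37 /M, k3 = 1640 /M/s, Ea3 = 39.0 kJ/mol, ΔH3 = −79.0 kJ/mol)
    second substrate + free catalyst ⇌ catalyst intermediate B (K4 = 1110 /M, k4 = 24700 /M/s, Ea4 = 23.0 kJ/mol, ΔH4 = −39.0 kJ/mol)
    target ⇌ isomer of the product (K5 = 1.0, k5 = 0.0164 /s, Ea5 = 68.0 kJ/mol, ΔH5 = −34.0 kJ/mol)
    (constants at 5 °C)

Who makes target? Starting material binds free catalyst as catalyst intermediate A, and reagent releases target from it. Second substrate binds free catalyst as catalyst intermediate B, and reagent releases second product from that.

How fast does target lose its purity? The isomerisation is a first-order pair, forward 0.0164 /s and back at that constant divided by 1.0. A two-state exchange relaxes at the sum of its two constants. The inverse of that sum at 5 °C is 30.5 s; I call it the memory time. A batch starts as pure target, and its share falls towards a floor of 50.0%. The excess over the floor decays with the memory time.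

But births are spread out. What then? I take two limits for north-west. Target born at the first instant ends at 63.5%. Target born steadily over 40 s ends at 77.9%. I place north-west between them and no closer.

How do the other flasks lean? Divide the target rate by the second-product rate and time drops out. At a given reagent level, this selectivity factor follows the fraction of starting material over the fraction of second substrate. I take this because the half-lives of catalyst intermediate A and catalyst intermediate B by their release steps alone, at the charged north-west concentrations, are 0.22 s and 0.044 s, far shorter than the run. In east, the starting-material fraction is small early, so births come late and the target is younger. I put east above north-west. In south-east, the first portion starts the second-substrate fraction at half, so births come early. I put south-east below north-west.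

And the cold flask? At −35 °C the forward constant falls to 1.17 × 10⁻⁴ /s. Its time of 8510 s far exceeds the feed, so I let the clock stand still during the feed. Taking the warming at the end of the feed, south-west ages for 25.0 s. Target born before warming ends at 72.0%, and target born steadily afterwards at 84.1%. I commit to south-west as best, with east next.

The forecast names south-west, with 80% for south-west, 78.5% for east, 72.8% for south-east and 75.2% for north-west, and its grounds include “cold feed makes little target and almost no isomer”.

The simulation gives 80.1% for south-west, 78.2% for east, 72.3% for south-east and 74.9% for north-west, so the best flask is south-west. South-east stands below north-west, north-west below east, and east below south-west.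

Read back through the memory time, the south-west share equals that of one batch of age 15.5 s, inside its warm window of 25.0 s. A neighbouring run is the same south-west flask read at 25 s. Its warm window is 10.0 s, so the same limits run from 86.0% to 92.6%. That reading shows 89.8%, one batch of age 6.96 s. At 25.0 s this south-west neighbour holds target at 0.863% and isomer of the product at 0.0983% of the starting material charged.

All constants are made up; the flask was simulated.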